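All runs stem from a simulated flask with constants of no real substance; the scatter is artificial.

I take target to be made from substrate and spent with partner, so I compare its making with its spending at one moment. I assume two steps in series, substrate + partner → target and target + partner → over-reaction product, each first order in c(partner). Then c(partner) cancels, and making over spending is c(substrate)/(S·c(target)), where S is the rate constant of spending over that of making. In this scheme target peaks where that ratio reaches one.

| flask | substrate | partner | remark | time |
|---|---|---|---|---|
| south-east | 0.40 M | 0.46 equiv | run made earlier |  |
| south | 0.40 M | 1.3 equiv | run made earlier |  |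
| north-east | 0.40 M | 2.9 equiv | run made earlier |  |
| alder | 0.40 M | 0.600 equiv |  | 20 min |
| maple | 0.40 M | 1.20 equiv |  | 20 min |
| ash | 0.40 M | 2.50 equiv |  | 20 min |

| run | time / min | target / % |
|---|---|---|
| south-east | 1.00 | 3.8 |
| south-east | 2.00 | 6.5 |
| south-east | 4.00 | 11.8 |
| south-east | 8.00 | 18.9 |
| south-east | 15.0 | 22.5 |
| south | 3.00 | 22.3 |
| south | 6.00 | 28.9 |
| south | 8.00 | 30.9 |
| south | 12.0 | 32.9 |
| south | 15.0 | 33.0 |
| north-east | 3.00 | 32.0 |
| north-east | 6.00 | 30.4 |
| north-east | 8.00 | 27.3 |
| north-east | 12.0 | 20.5 |
| north-east | 15.0 | 17.4 |

(readings scatter by 0.5 percentage points)

- "hardly changes" means that all values lie within two and a half points (for a concentration: within two and a half percent of the largest)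

1. amount of target at the end, in percent of the substrate charged for alder, maple, ash, in this order
2. how that number moves from the first to the last of them (rises, then falls / falls all the way / hardly changes / rises all the way / falls, then rises)

Which numbers must I know well? The substrate charge and the partner equivalents drop out of the ratio. In this scheme they tell how far a flask gets in 20 min, not at what ratio a peak would lie. The peak height does matter, since in this scheme it depends on S. Taking the north-east 32.0% in place of the south 33.0% as that height moves S by 0.0615. The south readings 32.9% and 33.0% agree within the scatter of 0.5 percentage points, so I use the south plateau.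

For S near one, the logarithm of the inverse peak height exceeds one by 0.5(S − 1). That gives a reading of S = 1.22, the spend factor, a selectivity factor. On that reading, and in this scheme, the peak stands where c(substrate) is 40.3% of the charge.

Alder lies near south-east, still rising at 22.5%, so I expect its ratio above one. Maple lies near south, so I expect about 33.0%. Ash lies near north-east, which has fallen to 17.4%, so I expect its ratio below one.

The forecast gives 27%, 32.8% and 20%, a row that rises, then falls. For ash it says “it has passed the maximum and been eaten down”.

The flasks give 28.4%, 32.5% and 16.3%, a row that rises, then falls.

    substrate + partner → target (k = 0.222 M⁻¹ min⁻¹)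
    substrate + 2 partner → side product (k = 0.00312 M⁻² min⁻¹)
    partner + target → over-reaction product (k = 0.276 M⁻¹ min⁻¹)

In alder, target is made 3.80 times faster than used up, each step taken net, at 5.08 min, and this falls to 1.72 at 20.0 min. The spend factor carries that comparison over: c(substrate)/(S·c(target)) gives 1.76 for alder at the end, and for ash, with 8.90% substrate against 16.3% target, 0.448.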